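In this flask, 0.250 M of reagent cannot turn the whole racemate into product: each product takes one reagent, and the charge is half of the 0.500 M of substrate, so reagent is the limiting reagent. Free catalyst takes up left-handed substrate as catalyst intermediate A and right-handed substrate as catalyst intermediate B. Reagent turns each intermediate into its product and frees the catalyst, while added ligand can hold free catalyst as idle complex.

- Saturday's: left-handed substrate 0.25 M; right-handed substrate 0.25 M; reagent 0.25 M; free catalyst 38 mM; added ligand 92 mM; run made earlier
- flask: left-handed substrate 0.25 M; reagent 0.250 M; free catalyst 25 mM; added ligand 92 mM; right-handed substrate 0.25 M

Saturday's run (percent of the left-handed substrate and right-handed substrate together charged)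

| time / h | left-handed product / % | left-handed substrate / % |
|---|---|---|
| 8.00 | 18.2 | 31.5 |
| 15.0 | 22.0 | 27.2 |
| 20.0 | 23.0 | 25.6 |
| 30.0 | 23.8 | 24.4 |
| 40.0 | 24.5 | 25.0 |

(readings scatter by 0.5 percentage points)

- free catalyst is single-handed; left-handed substrate and right-handed substrate are mirror images of each other, charged as a racemate, each of them at the stated concentration
- reactions considered so far: free catalyst + left-handed substrate <-> catalyst intermediate A; free catalyst + right-handed substrate <-> catalyst intermediate B; reagent + catalyst intermediate A -> free catalyst + left-handed product; reagent + catalyst intermediate B -> free catalyst + right-handed product; free catalyst + added ligand <-> idle complex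
- no earlier run changes the charge of free catalyst; that part of a forecast is a guess

* apparent order in free catalyst when 50% of the left-handed substrate and right-handed substrate together are converted (percent change of the rate of making left-handed product for one percent more free catalyst charged)

What counts as converted? Substrate that has gone, whether it is now product or still sits on the catalyst. So at 50% the substrate consumed equals the reagent charged, yet reagent has paid only for the product. The reagent left therefore equals [catalyst intermediate A] + [catalyst intermediate B].

How large can that be? Take the hold-up ceiling, catalyst charged over racemate charged: 5.00%. At the late end, with reagent gone, conversion stands above one half by the hold-up, which cannot pass this ceiling.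

Does Saturday's run respect its own ceiling? That ceiling is 7.60%. At 30.0 h, left-handed product and left-handed substrate read 1.8 percentage points short of their half of the racemate, a reading with a scatter of 0.5 points on each figure, and that lies inside it.

And the order? The rate is proportional to [reagent][catalyst intermediate A]. At the look point [reagent] is itself the catalyst-held substrate, so the catalyst charge enters through both factors, and I reckon about 2.

The forecast says 2.1, a little above my figure, holding that “both factors scale with catalyst charged”. The flask gives 2.1.

    free catalyst + left-handed substrate ⇌ catalyst intermediate A (K = 4.49 M⁻¹, k = 2.71 M⁻¹ min⁻¹)
    free catalyst + right-handed substrate ⇌ catalyst intermediate B (K = 12.5 M⁻¹, k = 2.38 M⁻¹ min⁻¹)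
    reagent + catalyst intermediate A → free catalyst + left-handed product (k = 0.174 M⁻¹ min⁻¹)
    reagent + catalyst intermediate B → free catalyst + right-handed product (k = 0.0753 M⁻¹ min⁻¹)
    free catalyst + added ligand ⇌ idle complex (K = 7.24 M⁻¹, k = 0.0139 M⁻¹ min⁻¹)

In this flask reagent turned both intermediates over while it lasted: it stood at 22.0% of its charge at 0.600 d, and conversion reached 50% later, at 1.23 d, with left-handed product forming at 0.0144 M d⁻¹. With reagent down to 0.148% at 3.00 d, the left-handed and right-handed products stood at 23.9% and 26.1%, and at 6.00 d catalyst intermediate A and catalyst intermediate B held 15.9% and 38.4% of the catalyst, a hold-up of 2.72% of the racemate against the ceiling of 5.00%.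

(The data were generated by integration for an exercise, noise included.)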